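**Strategy.** The benzene ring of the target carries oxygen on C3 and C5 and the 2-oxoheptadecyl chain on C1 (phenyl numbering), the pattern of an aromatised 5-substituted cyclohexane-1,3-dione. The route therefore builds the ring saturated and oxidises it late. One Michael–Claisen annulation between dimethyl malonate and a methyl enone forms the C1–C2 and C3–C4 ring bonds and places both ring oxygens 1,3 to each other: the enone supplies C1, C6, C5 and C4, the malonate C2 and C3. The annulation precursor is the E-enone CH3COCH=CHCH2–C(OCH2CH2O)–C15H31, in which the side-chain ketone is masked as a dioxolane.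

Key step: step 5

Remark: the two stereocentres created in step 5 are drawn as the racemic trans isomer expected under equilibrating conditions; both disappear in step 6, and the target is achiral.

**Step 1**
Reactants: 1 palmitoyl chloride; 2 Meldrum's acid
Product: 4 methyl 3-oxooctadecanoate, via acyl Meldrum's acid 3 (not isolated)
Conditions: pyridine (2 equiv), CH2Cl2, 0 °C to rt; aq HCl wash, concentrate; then MeOH, reflux
Reagents that add atoms: methanol, CO
Why: C-acylation of the acidic methylene of Meldrum's acid by the acid chloride, followed by methanolysis of the acyl Meldrum's acid with loss of acetone and CO2, is the standard Meldrum's acid route to methyl β-keto esters and carries the whole C16 acyl chain into the product.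

**Step 2**
Reactants: 4 methyl 3-oxooctadecanoate
Product: 5 methyl 2-(2-pentadecyl-1,3-dioxolan-2-yl)acetate
Conditions: ethylene glycol (4 equiv), p-TsOH·H2O (cat.), toluene, reflux, Dean–Stark trap
Reagents that add atoms: ethylene glycol, OCCO
Why: acid-catalysed ketalisation with azeotropic removal of water converts only the ketone carbonyl into the 1,3-dioxolane, the most hydrolysis-resistant of the simple ketals and one that is inert to the hydride and alkoxide steps ahead.

**Step 3**
Reactants: 5 methyl 2-(2-pentadecyl-1,3-dioxolan-2-yl)acetate
Product: 6 2-(2-pentadecyl-1,3-dioxolan-2-yl)acetaldehyde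
Conditions: i-Bu2AlH (DIBAL-H, 1.1 equiv), CH2Cl2, −78 °C; MeOH quench, aq KNaC4H4O6; used crude at once
Reagents that add atoms: none
Why: partial reduction of an ester at low temperature should stop at the aluminium hemiacetal, which is stabilised by chelation to a dioxolane oxygen and releases the aldehyde only on work-up.

**Step 4**
Reactants: 6 2-(2-pentadecyl-1,3-dioxolan-2-yl)acetaldehyde; 7 1-(triphenylphosphoranylidene)propan-2-one
Product: 8 (E)-5-(2-pentadecyl-1,3-dioxolan-2-yl)pent-3-en-2-one
Conditions: 7 (1.3 equiv), CH2Cl2, rt to 40 °C
Reagents that add atoms: none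
Why: the Wittig reaction of a ketone-stabilised ylide is E-selective through reversible, thermodynamically controlled oxaphosphetane formation and needs no added base, so the enolisable β-ketal aldehyde is not exposed to conditions that could eliminate a ketal oxygen.

**Step 5**
Reactants: 8 (E)-5-(2-pentadecyl-1,3-dioxolan-2-yl)pent-3-en-2-one; 9 dimethyl malonate
Product: 11 methyl trans-2-hydroxy-4-oxo-6-[(2-pentadecyl-1,3-dioxolan-2-yl)methyl]cyclohex-2-ene-1-carboxylate (racemic), via Michael adduct 10 (not isolated)
Conditions: 9 (1.2 equiv), NaOMe (1.1 equiv), MeOH, rt, then add 8 and reflux; cool to 0 °C, 1 M HCl to pH 4, immediate extraction into EtOAc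
Reagents that add atoms: none
Why: Sodium dimethyl malonate adds 1,4 to the enone (bond C1–C2), proton transfer moves the resulting enolate to the methyl side of the ketone, and this enolate acylates on one malonate ester with loss of methoxide (bond C3–C4); deprotonation of the vinylogous acid so formed pulls the equilibria to the product. The closest known reaction type is the Michael–Claisen (Michael–Dieckmann) condensation of alk-3-en-2-ones with malonates, the standard entry to 5-alkylcyclohexane-1,3-diones and 5-alkylresorcinols. The single ring closes in the 6-exo-trig mode, the enolate carbon attacking an ester carbonyl that lies outside the forming ring. The stereocentre at C1 arises in the conjugate addition without bias (racemic), and the one at C2 is set by thermodynamic control, because this carbon is epimerisable (alpha to the ester and to the enol) and should settle with the ester trans to the neighbouring side chain, both pseudo-equatorial. The selectivity needed is conjugate addition ahead of gamma-deprotonation of the enone, which could open the dioxolane by vinylogous beta-elimination; it is secured by the soft, weakly basic malonate anion kept in slight excess over methoxide and by the cyclic ketal, whose tethered alkoxide is a poor leaving group that can re-add.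

**Step 6**
Reactants: 11 methyl trans-2-hydroxy-4-oxo-6-[(2-pentadecyl-1,3-dioxolan-2-yl)methyl]cyclohex-2-ene-1-carboxylate
Product: 13 methyl 2,4-dihydroxy-6-[(2-pentadecyl-1,3-dioxolan-2-yl)methyl]benzoate, via bromo dione 12 (not isolated)
Conditions: NaOMe (1.0 equiv), anhydrous DMF, 0 °C; Br2 (1.0 equiv), 0 °C to rt; then 70–80 °C; poured into ice-cold aq NaHCO3
Reagents that add atoms: none
Why: the sodium enolate of the cyclic 1,3-dione is brominated at the carbon between the two carbonyls and the bromo dione then loses HBr on warming and tautomerises to the aromatic ring (halogenative dehydrogenation of a dihydroresorcylate), with only one equivalent of HBr released into anhydrous, weakly basic DMF so that the dioxolane should persist, with the ester deactivating the new ring towards further bromination, and with both stereocentres becoming sp2.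

**Step 7**
Reactants: 13 methyl 2,4-dihydroxy-6-[(2-pentadecyl-1,3-dioxolan-2-yl)methyl]benzoate
Product: 16 1-(3,5-dihydroxyphenyl)heptadecan-2-one (target), via carboxylic acid 14 (not isolated), via ketal resorcinol 15 (not isolated)
Conditions: 2 M aq NaOH (excess), 1,4-dioxane, reflux, argon, until CO2 loss is complete; then 3 M HCl to pH 1, 40 °C
Reagents that add atoms: water, O
Why: saponification of the hindered salicylate-type ester and protodecarboxylation of the resulting electron-rich 2,4-dihydroxybenzoate (ipso-protonation of the ring, then loss of CO2) take place in hot alkali, in which the dioxolane is inert, so that the ketone is released by acid-catalysed ketal hydrolysis only after the carboxyl group has gone and cannot lactonise onto it.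

**Compound list**
1 | palmitoyl chloride (hexadecanoyl chloride) | CCCCCCCCCCCCCCCC(=O)Cl | starting material
2 | Meldrum's acid (2,2-dimethyl-1,3-dioxane-4,6-dione) | CC1(C)OC(=O)CC(=O)O1 | starting material
3 | 5-(1-hydroxyhexadecylidene)-2,2-dimethyl-1,3-dioxane-4,6-dione (acyl Meldrum's acid, not isolated) | CCCCCCCCCCCCCCCC(O)=C1C(=O)OC(C)(C)OC1=O | intermediate
4 | methyl 3-oxooctadecanoate | CCCCCCCCCCCCCCCC(=O)CC(=O)OC | intermediate
5 | methyl 2-(2-pentadecyl-1,3-dioxolan-2-yl)acetate | CCCCCCCCCCCCCCCC1(CC(=O)OC)OCCO1 | intermediate
6 | 2-(2-pentadecyl-1,3-dioxolan-2-yl)acetaldehyde | CCCCCCCCCCCCCCCC1(CC=O)OCCO1 | intermediate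
7 | 1-(triphenylphosphoranylidene)propan-2-one | CC(=O)C=P(c1ccccc1)(c1ccccc1)c1ccccc1 | starting material
8 | (E)-5-(2-pentadecyl-1,3-dioxolan-2-yl)pent-3-en-2-one | CCCCCCCCCCCCCCCC1(C/C=C/C(C)=O)OCCO1 | intermediate
9 | dimethyl malonate | COC(=O)CC(=O)OC | starting material
10 | dimethyl 2-[4-oxo-1-(2-pentadecyl-1,3-dioxolan-2-yl)pentan-2-yl]propanedioate (racemic Michael adduct, not isolated) | CCCCCCCCCCCCCCCC1(CC(CC(C)=O)C(C(=O)OC)C(=O)OC)OCCO1 | intermediate
11 | methyl trans-2-hydroxy-4-oxo-6-[(2-pentadecyl-1,3-dioxolan-2-yl)methyl]cyclohex-2-ene-1-carboxylate (racemic, relative configuration shown) | CCCCCCCCCCCCCCCC1(C[C@@H]2CC(=O)C=C(O)[C@H]2C(=O)OC)OCCO1 | intermediate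
12 | methyl trans-3-bromo-2-hydroxy-4-oxo-6-[(2-pentadecyl-1,3-dioxolan-2-yl)methyl]cyclohex-2-ene-1-carboxylate (racemic, not isolated) | CCCCCCCCCCCCCCCC1(C[C@@H]2CC(=O)C(Br)=C(O)[C@H]2C(=O)OC)OCCO1 | intermediate
13 | methyl 2,4-dihydroxy-6-[(2-pentadecyl-1,3-dioxolan-2-yl)methyl]benzoate | CCCCCCCCCCCCCCCC1(Cc2cc(O)cc(O)c2C(=O)OC)OCCO1 | intermediate
14 | 2,4-dihydroxy-6-[(2-pentadecyl-1,3-dioxolan-2-yl)methyl]benzoic acid (present as its sodium salt, not isolated) | CCCCCCCCCCCCCCCC1(Cc2cc(O)cc(O)c2C(=O)O)OCCO1 | intermediate
15 | 5-[(2-pentadecyl-1,3-dioxolan-2-yl)methyl]benzene-1,3-diol (not isolated) | CCCCCCCCCCCCCCCC1(Cc2cc(O)cc(O)c2)OCCO1 | intermediate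
16 | 1-(3,5-dihydroxyphenyl)heptadecan-2-one | CCCCCCCCCCCCCCCC(=O)Cc1cc(O)cc(O)c1 | target

**Total step count:** 7
**Longest linear sequence:** 7 steps (from 1 to 16)

**Steps most likely to fail**

Step 5. Gamma-deprotonation of the enone may compete with conjugate addition and open the ketal by vinylogous elimination, or the Michael adduct may stall before ring closure. The fallback exchanges the roles of donor and acceptor and sets out from aldehyde 6. A Wittig reaction with methyl (triphenylphosphoranylidene)acetate in CH2Cl2 should give methyl (E)-4-(2-pentadecyl-1,3-dioxolan-2-yl)but-2-enoate F1, whose gamma-hydrogens are less acidic than those of the enone. Methyl acetoacetate and NaOMe in MeOH at reflux should then add 1,4 to give dimethyl 2-acetyl-3-[(2-pentadecyl-1,3-dioxolan-2-yl)methyl]pentanedioate F2, which is not isolated. Its acetyl methyl enolate should close onto the chain ester in a Dieckmann-type acylation and give the same ring, so the route is rejoined at compound 11.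

Step 6. The HBr released may strip the dioxolane, after which the freed ketone enol could lactonise onto the ortho ester, and the new electron-rich ring may be brominated further. The fallback avoids halogen and acid and sets out from compound 11. Double deprotonation with LiN(SiMe3)2 in THF at −78 °C and O-silylation with Me3SiCl should give methyl 6-[(2-pentadecyl-1,3-dioxolan-2-yl)methyl]-2,4-bis(trimethylsilyloxy)cyclohexa-1,3-diene-1-carboxylate F3. DDQ in toluene at rt should dehydrogenate this 1,3-cyclohexadiene to methyl 6-[(2-pentadecyl-1,3-dioxolan-2-yl)methyl]-2,4-bis(trimethylsilyloxy)benzoate F4. K2CO3 in MeOH should then remove the silyl groups, and the route is rejoined at compound 13.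

Step 3. The reduction may run past the aldehyde oxidation level, and the β-ketal aldehyde may undergo elimination during isolation. The fallback adjusts the oxidation level in two controlled stages and sets out from ester 5. LiAlH4 in THF at 0 °C should give 2-(2-pentadecyl-1,3-dioxolan-2-yl)ethan-1-ol F5, a stable compound that can be purified. Oxidation with Dess–Martin periodinane buffered with NaHCO3 in CH2Cl2 should return the aldehyde, used at once, and the route is rejoined at compound 6.

**Further compounds**
F1 | step 5 | methyl (E)-4-(2-pentadecyl-1,3-dioxolan-2-yl)but-2-enoate | CCCCCCCCCCCCCCCC1(C/C=C/C(=O)OC)OCCO1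
F2 | step 5 | dimethyl 2-acetyl-3-[(2-pentadecyl-1,3-dioxolan-2-yl)methyl]pentanedioate (mixture of diastereomers, not isolated) | CCCCCCCCCCCCCCCC1(CC(CC(=O)OC)C(C(C)=O)C(=O)OC)OCCO1
F3 | step 6 | methyl 6-[(2-pentadecyl-1,3-dioxolan-2-yl)methyl]-2,4-bis(trimethylsilyloxy)cyclohexa-1,3-diene-1-carboxylate (racemic) | CCCCCCCCCCCCCCCC1(CC2CC(O[Si](C)(C)C)=CC(O[Si](C)(C)C)=C2C(=O)OC)OCCO1
F4 | step 6 | methyl 6-[(2-pentadecyl-1,3-dioxolan-2-yl)methyl]-2,4-bis(trimethylsilyloxy)benzoate | CCCCCCCCCCCCCCCC1(Cc2cc(O[Si](C)(C)C)cc(O[Si](C)(C)C)c2C(=O)OC)OCCO1
F5 | step 3 | 2-(2-pentadecyl-1,3-dioxolan-2-yl)ethan-1-ol | CCCCCCCCCCCCCCCC1(CCO)OCCO1
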